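## Structural features

The target is a trans-fused bicyclo[5.3.0]decane; azulene numbering (C1–C8a) is used for the rings and C1'–C5' for the side chain. The cyclopentane (C1, C2, C3, C3a, C8a) shares the C3a–C8a bond with the cycloheptane (C3a, C4–C8, C8a). C3a is quaternary and carries the angular methyl, and the C8a hydrogen is trans to it. C1 carries the side chain through the tertiary carbinol C1' (methyl, free hydroxyl), and the chain ends in a secondary allylic acetate at C4' beside an isopropenyl group. C1', C1, C8a and C3a are four contiguous stereocentres; C5 (acetoxy, trans to the C3a methyl) is separated from C3a only by C4, and C4' is remote. The fragile parts are the two allylic acetates (ionisation, allylic transposition), the tertiary alcohol (dehydration) and the 1,1-disubstituted alkenes at C6 and C5' (migration, reduction). The real difficulty is the seven-membered ring with its all-carbon quaternary centre at the ring fusion, followed by C1' and C5, which no ring controls directly. The key step uses the sequence C3a–C4–C5(O)–C6–C7–C8–C8a: an oxygenated C5 between C4 and the three carbons C6–C8 is what remains when a C6–C7–C8 cyclopropane, carrying a C4=C5 enol ether on C6 and the C8a=C3a cyclopentene bond on C8, undergoes a [3,3] shift.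

## Logic of the disconnections

35 ⇒ 34. The two secondary C–O acyl bonds are cut last. No ester then has to survive an organometallic step. The forward step must acylate two secondary hydroxyls and leave the tertiary one free, which steric differentiation allows.

34 ⇒ 33 ⇒ 23 + 30. The C1'–C2' bond is cut between a methyl ketone and a primary carbanion. This removes the whole chain, including C4', as a separately made fragment. The forward addition must choose one face of the ketone (Felkin–Anh control from C1), must not enolise the ketone, and must tolerate the free C5 hydroxyl.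

23 ⇒ 22 ⇒ 21. The acetyl group is masked again and the C5–H bond is cut back to an enone. The hydride has to arrive on the face of the angular methyl, which a simple hydride would be expected to avoid, so a reagent-controlled reduction is required.

21 ⇒ 19 ⇒ 18 ⇒ 17. The exocyclic carbon on C6 and the C8a–H bond are removed. Both come from the two functional groups that the key step leaves behind: the C5=C6 enol silane (aminomethylation, then elimination) and the C8=C8a alkene (hydrogenation anti to the methyl). The demand is α-face delivery of hydrogen and an amine that survives until it is quaternised.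

17 ⇒ 16 (key disconnection). The C3a–C4 bond is cut and the C6–C8 bond is restored. The seven-membered ring and the quaternary centre disappear together, and the problem shrinks to a cis-1,2-disubstituted cyclopropane on a cyclopentene. The forward step needs the cis geometry and one absolute configuration of the cyclopropane, because these decide the configuration of C3a.

16 ⇒ 15 ⇒ 14 ⇒ 13 ⇒ 12. The enol silane goes back to a methyl ketone, and the C4–C5 bond is cut to an aldehyde and then to a primary alcohol. The alcohol is kept because it is the handle for a directed asymmetric cyclopropanation. The cis-cyclopropyl carbonyl compounds must be handled cold and without strong acid or base.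

12 ⇒ 10 + 11. Both C7 bonds of the cyclopropane are cut. The forward step must be stereospecific (Z-alkene to cis-cyclopropane), enantioface-selective by reagent control, and must leave the tetrasubstituted ring alkene alone.

10 ⇒ 9 ⇒ 7 + 8. The C6=C8 double bond is cut to an aldehyde and a phosphonate. The demand is Z-selectivity on a hindered, fully substituted enal.

7 ⇒ 6 ⇒ 5. The C3a–C8a bond of the cyclopentene is cut (aldol condensation), and the dicarbonyl compound is traced to a cyclohexane-1,2-diol. The aldehyde α-carbon must attack the ketone, which amine catalysis secures.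

5 ⇒ 4 ⇒ 3 ⇒ 1. The ketal, then the acetyl group (from the isopropenyl group), then the diol are removed. The acetyl group is unmasked and protected while the ring is still a saturated cyclohexane. A free acetyl group next to the cyclopentene double bond would be a β,γ-unsaturated ketone whose easy enolisation would destroy the only stereocentre.

30 ⇒ 29 ⇒ 28 ⇒ 27 ⇒ 25 + 26, 25 ⇒ 24. The iodide is traced to a chloride, the C4' stereocentre to an isopropenyl ketone (catalytic asymmetric reduction), and the ketone to an acylation of an alkenyl Grignard reagent. The demand is clean mono-addition to the acyl unit without loss of HCl.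

## Other disconnections considered

Alternative 1: The cut removes C3a–C4 and C1–C8a together with the C1'–O bond, back to the acyclic (2Z,6E,10E)-3,7,11,15-tetramethylhexadeca-2,6,10,14-tetraen-1-ol A1. In the forward direction an acid would ionise the Z-allylic alcohol; the allyl cation would close on C3a while the next alkene closes on C8a, and water would trap the C1' cation to give the bicyclic tertiary alcohol A2.
- In favour: both rings, three ring stereocentres and the tertiary carbinol would arise in one operation from a C20 chain. On step count, and on the way C1' is set (inside the cascade, not by an acyclic 1,2-addition), this is better than the chosen plan.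
- Against: outside an enzyme nothing enforces the seven-membered closure at the more substituted alkene carbon over six-membered closure or plain elimination, and nothing sets the absolute configuration.
- Also against: A2 still lacks the oxygen at C5 and C4' and both exocyclic methylenes. These would have to come from two ene-type oxygenations with mixed regiochemistry and no control at C4'.
- Comparison: the chosen plan is longer but controls each stereocentre by a named element; Alternative 1 is shorter but rests on selectivities that cannot be argued from the substrate.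

Alternative 2: The cut removes C3a–C8a and C4–C5 and adds an oxygen bridge between C5 and C8a, back to the acetoxypyranone A3 with a tethered 1,1-disubstituted alkene. Loss of acetate would give a 3-oxidopyrylium, and an intramolecular (5+2) cycloaddition would give the oxygen-bridged tricyclic enone A4.
- In favour: two rings, the quaternary C3a and the C5–O bond would form in one thermal step, with the C5 oxygen in a fixed relation to the ring fusion and the complete side chain already in place. On rings formed per step and on the C5 configuration it is the equal or the better of the chosen plan, which needs a separate reagent-controlled reduction.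
- Against: A4 carries a C8 ketone, a C8a–O bond and a C6=C7 methyl alkene that the target does not have. Reductive C–O cleavage (with a new stereochemical question at C8a), deoxygenation at C8 and transposition of the alkene to the exocyclic position would cost several steps.
- Also against: the facial choice at C3a depends on the tether conformation, and A3 needs the C1/C1' pair made beforehand by acyclic control, which is the same problem as step 24 of the chosen plan, only earlier.
- Comparison: both key steps are thermal pericyclic reactions on known ground. The chosen plan uses both groups left by its key step directly, so its route after the key step is shorter and less corrective.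

Alternative 3: The cut removes C1–C1' (and the lactone C–O bond), back to methyl (5R)-5-(2,2-dimethoxyethyl)-5-methylcyclopent-1-ene-1-carboxylate A5 and (5S)-5-[(tert-butyldimethylsilyl)oxy]-6-methylhept-6-en-2-one A6. SmI2 would reduce A6 to a ketyl that adds to C1 of A5; protonation at C8a and lactonisation would give the cis-fused lactone A7.
- In favour: the C1–C1' bond, C1' and the C1/C8a relation would be set together in an ordered, samarium-bound transition state. On control of the tertiary carbinol this is the equal or the better of the acyclic addition in the chosen plan, and the side chain enters convergently.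
- Against: the quaternary C3a of A5 must be made enantioselectively by some other means. The seven-membered ring is not formed at all and would have to be built afterwards from the lactone carbonyl (C8) and the acetal arm (C4–C5), with C6, C7, the C5 oxygen and the methylene still missing.
- Also against: the intermolecular ketyl addition to a trisubstituted enoate competes with pinacol coupling and simple reduction of A6.
- Comparison: the chosen plan puts its key step on the hardest structural element (seven-membered ring plus quaternary centre); Alternative 3 puts it on the side-chain junction and leaves the ring problem open, at a clearly higher step count.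

Key step: step 13

Assumption: the (4R,5R)-dioxaborolane is taken to show with 10 the same sense of induction as with simple E- and Z-allylic alcohols (hydroxymethyl-bearing ring carbon 1S); the enantiomeric ligand would be used if the opposite sense were found.

## Route

Step 1
Reactants: 1 (S)-limonene
Product: 3 (1R,2R,4S)-1-methyl-4-(prop-1-en-2-yl)cyclohexane-1,2-diol, via limonene 1,2-oxide 2 (not isolated)
Conditions: mCPBA, CH2Cl2, 0 °C; then 1 M H2SO4 (aq), THF, 0 °C → rt
Reagents that add atoms: mCPBA, O=C(OO)c1cccc(Cl)c1; water, O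
Why: Prilezhaev epoxidation takes the more electron-rich trisubstituted ring alkene and spares the isopropenyl group; acid-catalysed trans-diaxial opening converts both epoxide epimers into the same trans-diol. C4 is not touched, and the two carbinol centres are erased in step 4.

Step 2
Reactants: 3 (1R,2R,4S)-1-methyl-4-(prop-1-en-2-yl)cyclohexane-1,2-diol
Product: 4 1-[(1S,3R,4R)-3,4-dihydroxy-4-methylcyclohexyl]ethan-1-one
Conditions: O3, CH2Cl2/MeOH, −78 °C; then Me2S, −78 °C → rt
Reagents that add atoms: ozone, [O-][O+]=O
Why: Ozonolysis with reductive work-up cleaves the only alkene to the methyl ketone. The stereocentre is here α to an ordinary saturated ketone, and the neutral conditions should not enolise it.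

Step 3
Reactants: 4 1-[(1S,3R,4R)-3,4-dihydroxy-4-methylcyclohexyl]ethan-1-one
Product: 5 (1R,2R,4S)-1-methyl-4-(2-methyl-1,3-dioxolan-2-yl)cyclohexane-1,2-diol
Conditions: HOCH2CH2OH, PPTS (cat.), benzene, reflux (Dean–Stark)
Reagents that add atoms: ethylene glycol, OCCO
Why: Acid-catalysed dioxolane formation driven by removal of water; the weak acid limits enolisation towards the ring stereocentre, and the trans-diol cannot form a competing bridged ketal.

Step 4
Reactants: 5 (1R,2R,4S)-1-methyl-4-(2-methyl-1,3-dioxolan-2-yl)cyclohexane-1,2-diol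
Product: 6 (3S)-3-(2-methyl-1,3-dioxolan-2-yl)-6-oxoheptanal
Conditions: NaIO4, NaHCO3, THF/H2O, 0 °C → rt
Reagents that add atoms: none
Why: Malaprade glycol cleavage opens the ring to the keto aldehyde at near-neutral pH, so the dioxolane and the stereocentre (now β to the aldehyde, not enolisable through it) are preserved.

Step 5
Reactants: 6 (3S)-3-(2-methyl-1,3-dioxolan-2-yl)-6-oxoheptanal
Product: 7 (5S)-2-methyl-5-(2-methyl-1,3-dioxolan-2-yl)cyclopent-1-ene-1-carbaldehyde
Conditions: piperidine (cat.), AcOH (cat.), toluene, 4 Å MS, rt → 50 °C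
Reagents that add atoms: none
Why: Enamine-mediated intramolecular aldol condensation: the aldehyde α-carbon attacks the methyl ketone (5-exo-trig, enolexo) and dehydration gives the tetrasubstituted enal. The stereocentre is allylic but not α to a carbonyl group, because the acetyl group is already a ketal.

Step 6
Reactants: 7 (5S)-2-methyl-5-(2-methyl-1,3-dioxolan-2-yl)cyclopent-1-ene-1-carbaldehyde; 8 methyl bis(2,2,2-trifluoroethyl)phosphonoacetate
Product: 9 methyl (2Z)-3-[(5S)-2-methyl-5-(2-methyl-1,3-dioxolan-2-yl)cyclopent-1-en-1-yl]prop-2-enoate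
Conditions: KN(SiMe3)2, 18-crown-6, THF, −78 °C
Reagents that add atoms: methyl bis(2,2,2-trifluoroethyl)phosphonoacetate (8), COC(=O)CP(=O)(OCC(F)(F)F)OCC(F)(F)F
Why: Still–Gennari modification of the Horner–Wadsworth–Emmons reaction: the electron-poor phosphonate under dissociating conditions eliminates fast from the kinetically formed adduct and should give the Z-enoate.

Step 7
Reactants: 9 methyl (2Z)-3-[(5S)-2-methyl-5-(2-methyl-1,3-dioxolan-2-yl)cyclopent-1-en-1-yl]prop-2-enoate
Product: 10 (2Z)-3-[(5S)-2-methyl-5-(2-methyl-1,3-dioxolan-2-yl)cyclopent-1-en-1-yl]prop-2-en-1-ol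
Conditions: i-Bu2AlH (2.2 equiv), CH2Cl2, −78 °C; potassium sodium tartrate (aq)
Reagents that add atoms: none
Why: 1,2-Reduction of the enoate by the aluminium hydride at low temperature gives the allylic alcohol without touching the alkene geometry or the ketal.

Step 8
Reactants: 10 (2Z)-3-[(5S)-2-methyl-5-(2-methyl-1,3-dioxolan-2-yl)cyclopent-1-en-1-yl]prop-2-en-1-ol; 11 diiodomethane
Product: 12 {(1S,2R)-2-[(5S)-2-methyl-5-(2-methyl-1,3-dioxolan-2-yl)cyclopent-1-en-1-yl]cyclopropyl}methanol
Conditions: Et2Zn, 11, DME, CH2Cl2, −10 °C; then 10 and (4R,5R)-2-butyl-N,N,N',N'-tetramethyl-1,3,2-dioxaborolane-4,5-dicarboxamide (1.2 equiv), −10 °C → rt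
Reagents that add atoms: diiodomethane (11), ICI
Why: Charette asymmetric Simmons–Smith cyclopropanation: the zinc alkoxide bound to the chiral dioxaborolane directs Zn(CH2I)2 to one face of the allylic alkene, and the syn addition turns the Z-alkene into the cis-cyclopropane. The tetrasubstituted ring alkene has no directing group and is hindered, so it should stay intact.

Step 9
Reactants: 12 {(1S,2R)-2-[(5S)-2-methyl-5-(2-methyl-1,3-dioxolan-2-yl)cyclopent-1-en-1-yl]cyclopropyl}methanol
Product: 13 (1S,2R)-2-[(5S)-2-methyl-5-(2-methyl-1,3-dioxolan-2-yl)cyclopent-1-en-1-yl]cyclopropane-1-carbaldehyde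
Conditions: Dess–Martin periodinane, pyridine, CH2Cl2, 0 °C
Reagents that add atoms: none
Why: Buffered Dess–Martin oxidation is neutral and cold, which should avoid both epimerisation of the cis-cyclopropane and the retro-Claisen rearrangement open to cis-2-alkenylcyclopropanecarbaldehydes (here further slowed by the fully substituted alkene terminus). The aldehyde is used at once.

Step 10
Reactants: 13 (1S,2R)-2-[(5S)-2-methyl-5-(2-methyl-1,3-dioxolan-2-yl)cyclopent-1-en-1-yl]cyclopropane-1-carbaldehyde
Product: 14 1-{(1S,2R)-2-[(5S)-2-methyl-5-(2-methyl-1,3-dioxolan-2-yl)cyclopent-1-en-1-yl]cyclopropyl}ethan-1-ol (both carbinol epimers)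
Conditions: MeMgBr, THF, −78 °C
Reagents that add atoms: methylmagnesium bromide, C[Mg]Br
Why: Grignard addition to the aldehyde; the new carbinol centre is of no consequence because it is oxidised in the next step.

Step 11
Reactants: 14 1-{(1S,2R)-2-[(5S)-2-methyl-5-(2-methyl-1,3-dioxolan-2-yl)cyclopent-1-en-1-yl]cyclopropyl}ethan-1-ol
Product: 15 1-{(1S,2R)-2-[(5S)-2-methyl-5-(2-methyl-1,3-dioxolan-2-yl)cyclopent-1-en-1-yl]cyclopropyl}ethan-1-one
Conditions: Dess–Martin periodinane, pyridine, CH2Cl2, 0 °C → rt
Reagents that add atoms: none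
Why: Dess–Martin oxidation of the secondary alcohol; the cyclopropyl α-hydrogen is kinetically hard to remove, so the cis relationship should be retained.

Step 12
Reactants: 15 1-{(1S,2R)-2-[(5S)-2-methyl-5-(2-methyl-1,3-dioxolan-2-yl)cyclopent-1-en-1-yl]cyclopropyl}ethan-1-one
Product: 16 tert-butyl[(1-{(1S,2R)-2-[(5S)-2-methyl-5-(2-methyl-1,3-dioxolan-2-yl)cyclopent-1-en-1-yl]cyclopropyl}ethenyl)oxy]dimethylsilane
Conditions: LiN(i-Pr)2, THF, −78 °C; TBSCl, DMPU, −78 → 0 °C
Reagents that add atoms: tert-butyldimethylsilyl chloride, CC(C)(C)[Si](C)(C)Cl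
Why: Kinetic deprotonation takes a methyl hydrogen (the cyclopropyl α-hydrogen is not removed), and O-silylation of the enolate gives the 1-silyloxyvinyl group without Lewis acid, so the ketal and the cis-cyclopropane are kept.

Step 13
Reactants: 16 tert-butyl[(1-{(1S,2R)-2-[(5S)-2-methyl-5-(2-methyl-1,3-dioxolan-2-yl)cyclopent-1-en-1-yl]cyclopropyl}ethenyl)oxy]dimethylsilane
Product: 17 tert-butyl(dimethyl){[(1S,3aR)-3a-methyl-1-(2-methyl-1,3-dioxolan-2-yl)-1,2,3,3a,4,7-hexahydroazulen-5-yl]oxy}silane
Conditions: toluene, 110 °C (sealed tube, argon, base-washed glass)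
Reagents that add atoms: none
Why: On heating, 16 should reach the conformation with both alkenyl groups folded over the three-membered ring and undergo a concerted suprafacial [3,3] shift through a boat-shaped transition state: C4 of the silyloxyvinyl group bonds to C3a of the cyclopentene while the strained C6–C8 bond breaks, leaving the C5=C6 enol silane and the C8=C8a alkene. The closest known reaction type is the Cope rearrangement of silyl enol ethers of cis-2-vinylcyclopropyl ketones to silyloxycyclohepta-1,4-dienes, including cases in which a cycloalkenyl partner delivers a ring-fusion quaternary carbon. The seven-membered ring closes by this pericyclic ring expansion, not by a polar cyclisation, and release of cyclopropane strain makes it irreversible. The new stereocentre C3a is controlled by the configuration of the cyclopropane: in the boat array only one face of the C8a=C3a bond can reach C4, and for the (1S,2R)-cyclopropane this places C4 trans and the methyl cis to the dioxolanyl group on C1, that is 3aR. The selectivity needed is therefore stereospecificity (cis geometry, one cyclopropane enantiomer), secured by the Z-olefination and the stereospecific, reagent-controlled cyclopropanation. The C1 substituent lies on the cyclopentene face remote from the cyclopropane, so the two elements are matched. The C3a methyl is forced inward towards the cyclopropane CH2, which raises the barrier and is the reason for heating; no alkyl C–H sits cis on the cyclopropane, so a homo-1,5-hydrogen shift cannot compete.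

Step 14
Reactants: 17 tert-butyl(dimethyl){[(1S,3aR)-3a-methyl-1-(2-methyl-1,3-dioxolan-2-yl)-1,2,3,3a,4,7-hexahydroazulen-5-yl]oxy}silane
Product: 18 (1S,3aR)-6-[(dimethylamino)methyl]-3a-methyl-1-(2-methyl-1,3-dioxolan-2-yl)-2,3,3a,4,6,7-hexahydroazulen-5(1H)-one (C6 epimers)
Conditions: CH2=NMe2+ I− (Eschenmoser's salt), CH2Cl2, rt; NaHCO3 (aq)
Reagents that add atoms: Eschenmoser's salt, C=[N+](C)C.[I-]
Why: Mannich-type aminomethylation of the enol silane by the iminium salt takes place at C6, the only position the regiodefined enol ether offers. The C6 configuration is irrelevant because that carbon becomes sp2 again in step 16.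

Step 15
Reactants: 18 (1S,3aR)-6-[(dimethylamino)methyl]-3a-methyl-1-(2-methyl-1,3-dioxolan-2-yl)-2,3,3a,4,6,7-hexahydroazulen-5(1H)-one
Product: 19 (1S,3aR,8aS)-6-[(dimethylamino)methyl]-3a-methyl-1-(2-methyl-1,3-dioxolan-2-yl)octahydroazulen-5(1H)-one (C6 epimers)
Conditions: H2 (1 atm), 10% Pd/C, EtOAc, rt
Reagents that add atoms: none
Why: Heterogeneous hydrogenation of the trisubstituted C8=C8a alkene; hydrogen should arrive on the α face, anti to both the angular methyl on C3a and the dioxolanyl group on C1, which gives the trans ring fusion (8aS).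

Step 16
Reactants: 19 (1S,3aR,8aS)-6-[(dimethylamino)methyl]-3a-methyl-1-(2-methyl-1,3-dioxolan-2-yl)octahydroazulen-5(1H)-one
Product: 21 (1S,3aR,8aS)-3a-methyl-6-methylidene-1-(2-methyl-1,3-dioxolan-2-yl)octahydroazulen-5(1H)-one, via trimethylammonium iodide 20 (not isolated)
Conditions: MeI, MeOH, rt; then NaHCO3 (aq), CH2Cl2, rt
Reagents that add atoms: none
Why: Quaternisation turns the amine into a leaving group, and mild base triggers E1cB elimination through the C5 enolate to the α-methylene ketone. The weak base should not move the alkene into the ring.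

Step 17
Reactants: 21 (1S,3aR,8aS)-3a-methyl-6-methylidene-1-(2-methyl-1,3-dioxolan-2-yl)octahydroazulen-5(1H)-one
Product: 22 (1S,3aR,5S,8aS)-3a-methyl-6-methylidene-1-(2-methyl-1,3-dioxolan-2-yl)decahydroazulen-5-ol
Conditions: (R)-2-methyl-CBS-oxazaborolidine (30 mol%), catecholborane, toluene, −78 °C
Reagents that add atoms: none
Why: Corey–Bakshi–Shibata reduction with the alkenyl side (C6) as the large and the C4 methylene as the small substituent; the (R)-catalyst should deliver hydride to the β face and give the 5S alcohol. Reagent control is chosen because an uncatalysed hydride would be expected to approach anti to the 1,3-related angular methyl and give the 5-epimer.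

Step 18
Reactants: 22 (1S,3aR,5S,8aS)-3a-methyl-6-methylidene-1-(2-methyl-1,3-dioxolan-2-yl)decahydroazulen-5-ol
Product: 23 1-[(1S,3aR,5S,8aS)-5-hydroxy-3a-methyl-6-methylidenedecahydroazulen-1-yl]ethan-1-one
Conditions: p-TsOH·H2O (cat.), THF/H2O (4:1), rt
Reagents that add atoms: water, O
Why: Acid-catalysed hydrolysis of the dioxolane; the acid is too dilute and too weak to ionise the secondary allylic alcohol, and the short contact at room temperature should not epimerise C1.

Step 19
Reactants: 24 3-chloropropanoyl chloride
Product: 25 3-chloro-N-methoxy-N-methylpropanamide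
Conditions: MeNHOMe·HCl, K2CO3, CH2Cl2/H2O, 0 °C
Reagents that add atoms: N,O-dimethylhydroxylamine hydrochloride, CNOC.Cl
Why: Schotten–Baumann acylation gives the Weinreb amide; the cold, weakly basic two-phase medium should not eliminate HCl from the β-chloro amide.

Step 20
Reactants: 25 3-chloro-N-methoxy-N-methylpropanamide; 26 isopropenylmagnesium bromide
Product: 27 1-chloro-4-methylpent-4-en-3-one
Conditions: 26, THF, −20 → 0 °C; cold 1 M HCl
Reagents that add atoms: isopropenylmagnesium bromide (26), CC(=C)[Mg]Br
Why: Weinreb ketone synthesis: the chelated tetrahedral adduct survives until acidic work-up, so neither a second addition nor conjugate addition to the enone product can occur.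

Step 21
Reactants: 27 1-chloro-4-methylpent-4-en-3-one
Product: 28 (3S)-1-chloro-4-methylpent-4-en-3-ol
Conditions: (R)-2-methyl-CBS-oxazaborolidine (15 mol%), catecholborane, toluene, −78 °C
Reagents that add atoms: none
Why: Corey–Bakshi–Shibata reduction of an α-substituted enone, a well-behaved substrate class; with the isopropenyl group as the large substituent the (R)-catalyst should give the 3S alcohol.

Step 22
Reactants: 28 (3S)-1-chloro-4-methylpent-4-en-3-ol
Product: 29 tert-butyl{[(3S)-5-chloro-2-methylpent-1-en-3-yl]oxy}dimethylsilane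
Conditions: TBSCl, imidazole, DMF, rt
Reagents that add atoms: tert-butyldimethylsilyl chloride, CC(C)(C)[Si](C)(C)Cl
Why: Standard silylation of the secondary allylic alcohol; the silyl ether survives the organometallic chemistry and leaves with fluoride at the end.

Step 23
Reactants: 29 tert-butyl{[(3S)-5-chloro-2-methylpent-1-en-3-yl]oxy}dimethylsilane
Product: 30 tert-butyl{[(3S)-5-iodo-2-methylpent-1-en-3-yl]oxy}dimethylsilane
Conditions: NaI, acetone, reflux
Reagents that add atoms: sodium iodide, [Na+].[I-]
Why: Finkelstein exchange at the primary carbon, driven by precipitation of NaCl; the stereocentre is not involved.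

Step 24
Reactants: 23 1-[(1S,3aR,5S,8aS)-5-hydroxy-3a-methyl-6-methylidenedecahydroazulen-1-yl]ethan-1-one; 30 tert-butyl{[(3S)-5-iodo-2-methylpent-1-en-3-yl]oxy}dimethylsilane
Product: 33 (2S,5S)-5-[(tert-butyldimethylsilyl)oxy]-2-[(1S,3aR,5S,8aS)-5-hydroxy-3a-methyl-6-methylidenedecahydroazulen-1-yl]-6-methylhept-6-en-2-ol, via alkyllithium 31 (not isolated), via alkylcerium dichloride 32 (not isolated)
Conditions: 30 (3 equiv), t-BuLi (6 equiv), Et2O, −78 °C; CeCl3 (anhydrous), THF, −78 °C; then 23, −78 °C; NH4Cl (aq)
Reagents that add atoms: tert-butyl{[(3S)-5-iodo-2-methylpent-1-en-3-yl]oxy}dimethylsilane (30), C=C(C)[C@H](CCI)O[Si](C)(C)C(C)(C)C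
Why: Iodine–lithium exchange and transmetalation give a weakly basic organocerium reagent (Imamoto conditions) that adds to the enolisable methyl ketone without enolising it; the first equivalent is spent on the C5 hydroxyl. By the Felkin–Anh model (C8a as the large group, attack past the C1 hydrogen) the chain should enter on the face that makes C1' S.

Step 25
Reactants: 33 (2S,5S)-5-[(tert-butyldimethylsilyl)oxy]-2-[(1S,3aR,5S,8aS)-5-hydroxy-3a-methyl-6-methylidenedecahydroazulen-1-yl]-6-methylhept-6-en-2-ol
Product: 34 (2S,5S)-2-[(1S,3aR,5S,8aS)-5-hydroxy-3a-methyl-6-methylidenedecahydroazulen-1-yl]-6-methylhept-6-ene-2,5-diol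
Conditions: Bu4NF, THF, 0 °C → rt
Reagents that add atoms: none
Why: Fluoride cleaves the silyl ether under non-acidic conditions, so the tertiary and allylic alcohols are not put at risk of ionisation.

Step 26
Reactants: 34 (2S,5S)-2-[(1S,3aR,5S,8aS)-5-hydroxy-3a-methyl-6-methylidenedecahydroazulen-1-yl]-6-methylhept-6-ene-2,5-diol
Product: 35 (3S,6S)-6-[(1S,3aR,5S,8aS)-5-acetoxy-3a-methyl-6-methylidenedecahydroazulen-1-yl]-6-hydroxy-2-methylhept-1-en-3-yl acetate (CNP0151143.1)
Conditions: Ac2O, pyridine, DMAP (cat.), CH2Cl2, 0 °C → rt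
Reagents that add atoms: acetic anhydride, CC(=O)OC(C)=O
Why: Nucleophile-catalysed acylation esterifies the two secondary alcohols and should leave the hindered tertiary C1' hydroxyl free under these mild conditions.

## Compound list

1 | (S)-limonene | C=C(C)[C@H]1CCC(C)=CC1 | starting material
2 | (4S)-limonene 1,2-oxide (cis/trans mixture) | C=C(C)[C@H]1CCC2(C)OC2C1 | intermediate
3 | (1R,2R,4S)-1-methyl-4-(prop-1-en-2-yl)cyclohexane-1,2-diol | C=C(C)[C@H]1CC[C@@](C)(O)[C@H](O)C1 | intermediate
4 | 1-[(1S,3R,4R)-3,4-dihydroxy-4-methylcyclohexyl]ethan-1-one | CC(=O)[C@H]1CC[C@@](C)(O)[C@H](O)C1 | intermediate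
5 | (1R,2R,4S)-1-methyl-4-(2-methyl-1,3-dioxolan-2-yl)cyclohexane-1,2-diol | CC2(OCCO2)[C@H]1CC[C@@](C)(O)[C@H](O)C1 | intermediate
6 | (3S)-3-(2-methyl-1,3-dioxolan-2-yl)-6-oxoheptanal | CC2(OCCO2)[C@H](CC=O)CCC(C)=O | intermediate
7 | (5S)-2-methyl-5-(2-methyl-1,3-dioxolan-2-yl)cyclopent-1-ene-1-carbaldehyde | CC2(OCCO2)[C@H]1CCC(C)=C1C=O | intermediate
8 | methyl bis(2,2,2-trifluoroethyl)phosphonoacetate | COC(=O)CP(=O)(OCC(F)(F)F)OCC(F)(F)F | starting material
9 | methyl (2Z)-3-[(5S)-2-methyl-5-(2-methyl-1,3-dioxolan-2-yl)cyclopent-1-en-1-yl]prop-2-enoate | CC2(OCCO2)[C@H]1CCC(C)=C1/C=C\C(=O)OC | intermediate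
10 | (2Z)-3-[(5S)-2-methyl-5-(2-methyl-1,3-dioxolan-2-yl)cyclopent-1-en-1-yl]prop-2-en-1-ol | CC2(OCCO2)[C@H]1CCC(C)=C1/C=C\CO | intermediate
11 | diiodomethane | ICI | starting material
12 | {(1S,2R)-2-[(5S)-2-methyl-5-(2-methyl-1,3-dioxolan-2-yl)cyclopent-1-en-1-yl]cyclopropyl}methanol | CC3(OCCO3)[C@H]1CCC(C)=C1[C@@H]2C[C@@H]2CO | intermediate
13 | (1S,2R)-2-[(5S)-2-methyl-5-(2-methyl-1,3-dioxolan-2-yl)cyclopent-1-en-1-yl]cyclopropane-1-carbaldehyde | CC3(OCCO3)[C@H]1CCC(C)=C1[C@@H]2C[C@@H]2C=O | intermediate
14 | 1-{(1S,2R)-2-[(5S)-2-methyl-5-(2-methyl-1,3-dioxolan-2-yl)cyclopent-1-en-1-yl]cyclopropyl}ethan-1-ol (carbinol epimers) | CC3(OCCO3)[C@H]1CCC(C)=C1[C@@H]2C[C@@H]2C(C)O | intermediate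
15 | 1-{(1S,2R)-2-[(5S)-2-methyl-5-(2-methyl-1,3-dioxolan-2-yl)cyclopent-1-en-1-yl]cyclopropyl}ethan-1-one | CC3(OCCO3)[C@H]1CCC(C)=C1[C@@H]2C[C@@H]2C(C)=O | intermediate
16 | tert-butyl[(1-{(1S,2R)-2-[(5S)-2-methyl-5-(2-methyl-1,3-dioxolan-2-yl)cyclopent-1-en-1-yl]cyclopropyl}ethenyl)oxy]dimethylsilane | CC3(OCCO3)[C@H]1CCC(C)=C1[C@@H]2C[C@@H]2C(=C)O[Si](C)(C)C(C)(C)C | intermediate
17 | tert-butyl(dimethyl){[(1S,3aR)-3a-methyl-1-(2-methyl-1,3-dioxolan-2-yl)-1,2,3,3a,4,7-hexahydroazulen-5-yl]oxy}silane | CC3(OCCO3)[C@H]1CC[C@]2(C)CC(O[Si](C)(C)C(C)(C)C)=CCC=C12 | intermediate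
18 | (1S,3aR)-6-[(dimethylamino)methyl]-3a-methyl-1-(2-methyl-1,3-dioxolan-2-yl)-2,3,3a,4,6,7-hexahydroazulen-5(1H)-one (C6 epimers) | CC3(OCCO3)[C@H]1CC[C@]2(C)CC(=O)C(CN(C)C)CC=C12 | intermediate
19 | (1S,3aR,8aS)-6-[(dimethylamino)methyl]-3a-methyl-1-(2-methyl-1,3-dioxolan-2-yl)octahydroazulen-5(1H)-one (C6 epimers) | CC3(OCCO3)[C@H]1CC[C@]2(C)CC(=O)C(CN(C)C)CC[C@@H]12 | intermediate
20 | N,N,N-trimethyl-1-[(1S,3aR,8aS)-3a-methyl-1-(2-methyl-1,3-dioxolan-2-yl)-5-oxodecahydroazulen-6-yl]methanaminium iodide (C6 epimers) | CC3(OCCO3)[C@H]1CC[C@]2(C)CC(=O)C(C[N+](C)(C)C)CC[C@@H]12.[I-] | intermediate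
21 | (1S,3aR,8aS)-3a-methyl-6-methylidene-1-(2-methyl-1,3-dioxolan-2-yl)octahydroazulen-5(1H)-one | CC3(OCCO3)[C@H]1CC[C@]2(C)CC(=O)C(=C)CC[C@@H]12 | intermediate
22 | (1S,3aR,5S,8aS)-3a-methyl-6-methylidene-1-(2-methyl-1,3-dioxolan-2-yl)decahydroazulen-5-ol | CC3(OCCO3)[C@H]1CC[C@]2(C)C[C@H](O)C(=C)CC[C@@H]12 | intermediate
23 | 1-[(1S,3aR,5S,8aS)-5-hydroxy-3a-methyl-6-methylidenedecahydroazulen-1-yl]ethan-1-one | CC(=O)[C@H]1CC[C@]2(C)C[C@H](O)C(=C)CC[C@@H]12 | intermediate
24 | 3-chloropropanoyl chloride | ClCCC(=O)Cl | starting material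
25 | 3-chloro-N-methoxy-N-methylpropanamide | CON(C)C(=O)CCCl | intermediate
26 | isopropenylmagnesium bromide | CC(=C)[Mg]Br | starting material
27 | 1-chloro-4-methylpent-4-en-3-one | C=C(C)C(=O)CCCl | intermediate
28 | (3S)-1-chloro-4-methylpent-4-en-3-ol | C=C(C)[C@H](CCCl)O | intermediate
29 | tert-butyl{[(3S)-5-chloro-2-methylpent-1-en-3-yl]oxy}dimethylsilane | C=C(C)[C@H](CCCl)O[Si](C)(C)C(C)(C)C | intermediate
30 | tert-butyl{[(3S)-5-iodo-2-methylpent-1-en-3-yl]oxy}dimethylsilane | C=C(C)[C@H](CCI)O[Si](C)(C)C(C)(C)C | intermediate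
31 | {(3S)-3-[(tert-butyldimethylsilyl)oxy]-4-methylpent-4-en-1-yl}lithium | C=C(C)[C@H](CC[Li])O[Si](C)(C)C(C)(C)C | intermediate
32 | dichloro{(3S)-3-[(tert-butyldimethylsilyl)oxy]-4-methylpent-4-en-1-yl}cerium | C=C(C)[C@H](CC[Ce](Cl)Cl)O[Si](C)(C)C(C)(C)C | intermediate
33 | (2S,5S)-5-[(tert-butyldimethylsilyl)oxy]-2-[(1S,3aR,5S,8aS)-5-hydroxy-3a-methyl-6-methylidenedecahydroazulen-1-yl]-6-methylhept-6-en-2-ol | C=C(C)[C@H](CC[C@](C)(O)[C@H]1CC[C@]2(C)C[C@H](O)C(=C)CC[C@@H]12)O[Si](C)(C)C(C)(C)C | intermediate
34 | (2S,5S)-2-[(1S,3aR,5S,8aS)-5-hydroxy-3a-methyl-6-methylidenedecahydroazulen-1-yl]-6-methylhept-6-ene-2,5-diol | C=C(C)[C@H](CC[C@](C)(O)[C@H]1CC[C@]2(C)C[C@H](O)C(=C)CC[C@@H]12)O | intermediate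
35 | (3S,6S)-6-[(1S,3aR,5S,8aS)-5-acetoxy-3a-methyl-6-methylidenedecahydroazulen-1-yl]-6-hydroxy-2-methylhept-1-en-3-yl acetate (CNP0151143.1) | C=C(C)[C@H](CC[C@](C)(O)[C@H]1CC[C@]2(C)C[C@H](OC(C)=O)C(=C)CC[C@@H]12)OC(C)=O | target

## Step count and least certain steps

Total step count: 26 (21 in the main line, 5 for the side-chain iodide 30).
Longest linear sequence: 21 steps (steps 1–18 and 24–26).

Step 13 (key step). The inward methyl on C3a may slow the rearrangement so much that, at the temperature it needs, one-centre epimerisation of the cyclopropane to the unreactive trans isomer or loss of the enol silane competes. The result would be incomplete conversion and eroded fidelity at C3a. Fallback, setting out from 7 and returning at 17: Wittig methylenation of 7 (Ph3P=CH2, THF) would give 2-[(1S)-2-ethenyl-3-methylcyclopent-2-en-1-yl]-2-methyl-1,3-dioxolane F1. An oxyallyl-cation (4+3) cycloaddition (1,1,3,3-tetrabromopropan-2-one, Fe2(CO)9, benzene, 60 °C) across the diene termini C3a and C7, anti to the dioxolanyl group, would give (1S)-4,6-dibromo-3a-methyl-1-(2-methyl-1,3-dioxolan-2-yl)-2,3,3a,4,6,7-hexahydroazulen-5(1H)-one F2. Zn–Cu couple with NH4Cl in MeOH would remove both bromines to give (1S,3aR)-3a-methyl-1-(2-methyl-1,3-dioxolan-2-yl)-2,3,3a,4,6,7-hexahydroazulen-5(1H)-one F3. Kinetic enolisation (LiN(i-Pr)2, −78 °C; TBSCl), which should take a C6 hydrogen in preference to the neopentyl C4 hydrogen, then gives 17.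

Step 17. The catalyst has to deliver hydride to the face of the 1,3-related angular methyl, which the substrate itself probably disfavours; this mismatch may erode the facial selectivity at C5. Fallback, setting out from 21 and returning at 22: substrate-controlled reduction with i-Bu2AlH (CH2Cl2, −78 °C), which should attack anti to the methyl, would give (1S,3aR,5R,8aS)-3a-methyl-6-methylidene-1-(2-methyl-1,3-dioxolan-2-yl)decahydroazulen-5-ol F4. Mitsunobu inversion (4-nitrobenzoic acid, PPh3, diisopropyl azodicarboxylate, THF, 0 °C) would give (1S,3aR,5S,8aS)-3a-methyl-6-methylidene-1-(2-methyl-1,3-dioxolan-2-yl)decahydroazulen-5-yl 4-nitrobenzoate F5. Methanolysis (K2CO3, MeOH) then gives 22.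

Step 15. On the metal surface the β-amino ketone may lose dimethylamine, after which the liberated enone would be saturated to a C6 methyl ketone. The C8=C8a bond may also migrate towards C1 before it is reduced, with loss of the C1 configuration. Fallback, setting out from 17 and returning at 21: the lithium enolate is unmasked from 17 (MeLi, THF, 0 °C → rt) and trapped with monomeric formaldehyde at −78 °C to give (1S,3aR)-6-(hydroxymethyl)-3a-methyl-1-(2-methyl-1,3-dioxolan-2-yl)-2,3,3a,4,6,7-hexahydroazulen-5(1H)-one F6. With no amine present, hydrogenation (H2, 5% Rh/Al2O3 or Pd/C, EtOAc) from the α face would give (1S,3aR,8aS)-6-(hydroxymethyl)-3a-methyl-1-(2-methyl-1,3-dioxolan-2-yl)octahydroazulen-5(1H)-one F7. Mesylation and elimination (MsCl, Et3N; then DBU) then give 21.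

Step 24. C2 and C8a differ only moderately in size, so the facial preference at the acetyl carbonyl may be weak or opposite to the Felkin–Anh prediction, which would give the C1' epimer. Fallback, setting out from 23 and returning at 34; it exchanges the roles of the two carbon groups, so the same facial preference delivers the other configuration at C1':
- Condensation of 23 with Me2NNH2 (EtOH, cat. AcOH) would give (1S,3aR,5S,8aS)-1-[1-(2,2-dimethylhydrazinylidene)ethyl]-3a-methyl-6-methylidenedecahydroazulen-5-ol F8.
- Its azaenolate (LiN(i-Pr)2, 2.2 equiv, THF, −78 → 0 °C) would open (R)-2-(prop-1-en-2-yl)oxirane F9 (from the racemate by hydrolytic kinetic resolution) at the CH2 terminus. This would give (3S)-6-(2,2-dimethylhydrazinylidene)-6-[(1S,3aR,5S,8aS)-5-hydroxy-3a-methyl-6-methylidenedecahydroazulen-1-yl]-2-methylhex-1-en-3-ol F10.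
- Hydrolysis of the hydrazone (CuCl2, THF/H2O, pH 7) would give (4S)-4-hydroxy-1-[(1S,3aR,5S,8aS)-5-hydroxy-3a-methyl-6-methylidenedecahydroazulen-1-yl]-5-methylhex-5-en-1-one F11.
- Addition of MeMgBr/CeCl3 (excess, THF, −78 °C) then gives 34, which continues with step 26.

## Further compounds

F1 | step 13 | 2-[(1S)-2-ethenyl-3-methylcyclopent-2-en-1-yl]-2-methyl-1,3-dioxolane | CC3(OCCO3)[C@H]1CCC(C)=C1C=C
F2 | step 13 | (1S)-4,6-dibromo-3a-methyl-1-(2-methyl-1,3-dioxolan-2-yl)-2,3,3a,4,6,7-hexahydroazulen-5(1H)-one (3a-methyl cis to the dioxolanyl group; bromine epimers) | CC3(OCCO3)[C@H]1CC[C@]2(C)C(Br)C(=O)C(Br)CC=C12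
F3 | step 13 | (1S,3aR)-3a-methyl-1-(2-methyl-1,3-dioxolan-2-yl)-2,3,3a,4,6,7-hexahydroazulen-5(1H)-one | CC3(OCCO3)[C@H]1CC[C@]2(C)CC(=O)CCC=C12
F4 | step 17 | (1S,3aR,5R,8aS)-3a-methyl-6-methylidene-1-(2-methyl-1,3-dioxolan-2-yl)decahydroazulen-5-ol | CC3(OCCO3)[C@H]1CC[C@]2(C)C[C@@H](O)C(=C)CC[C@@H]12
F5 | step 17 | (1S,3aR,5S,8aS)-3a-methyl-6-methylidene-1-(2-methyl-1,3-dioxolan-2-yl)decahydroazulen-5-yl 4-nitrobenzoate | CC3(OCCO3)[C@H]1CC[C@]2(C)C[C@H](OC(=O)c4ccc(cc4)[N+](=O)[O-])C(=C)CC[C@@H]12
F6 | step 15 | (1S,3aR)-6-(hydroxymethyl)-3a-methyl-1-(2-methyl-1,3-dioxolan-2-yl)-2,3,3a,4,6,7-hexahydroazulen-5(1H)-one (C6 epimers) | CC3(OCCO3)[C@H]1CC[C@]2(C)CC(=O)C(CO)CC=C12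
F7 | step 15 | (1S,3aR,8aS)-6-(hydroxymethyl)-3a-methyl-1-(2-methyl-1,3-dioxolan-2-yl)octahydroazulen-5(1H)-one (C6 epimers) | CC3(OCCO3)[C@H]1CC[C@]2(C)CC(=O)C(CO)CC[C@@H]12
F8 | step 24 | (1S,3aR,5S,8aS)-1-[1-(2,2-dimethylhydrazinylidene)ethyl]-3a-methyl-6-methylidenedecahydroazulen-5-ol | CN(C)N=C(C)[C@H]1CC[C@]2(C)C[C@H](O)C(=C)CC[C@@H]12
F9 | step 24 | (R)-2-(prop-1-en-2-yl)oxirane | C=C(C)[C@@H]1CO1
F10 | step 24 | (3S)-6-(2,2-dimethylhydrazinylidene)-6-[(1S,3aR,5S,8aS)-5-hydroxy-3a-methyl-6-methylidenedecahydroazulen-1-yl]-2-methylhex-1-en-3-ol | C=C(C)[C@H](CCC(=NN(C)C)[C@H]1CC[C@]2(C)C[C@H](O)C(=C)CC[C@@H]12)O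
F11 | step 24 | (4S)-4-hydroxy-1-[(1S,3aR,5S,8aS)-5-hydroxy-3a-methyl-6-methylidenedecahydroazulen-1-yl]-5-methylhex-5-en-1-one | C=C(C)[C@H](CCC(=O)[C@H]1CC[C@]2(C)C[C@H](O)C(=C)CC[C@@H]12)O
A1 | alternative 1 | (2Z,6E,10E)-3,7,11,15-tetramethylhexadeca-2,6,10,14-tetraen-1-ol | CC(C)=CCC/C(C)=C/CC/C(C)=C/CC/C(C)=C\CO
A2 | alternative 1 | (2S)-2-[(1S,3aR,8aS)-3a,6-dimethyl-1,2,3,3a,4,7,8,8a-octahydroazulen-1-yl]-6-methylhept-5-en-2-ol | CC(C)=CCC[C@](C)(O)[C@H]1CC[C@]2(C)CC=C(C)CC[C@@H]12
A3 | alternative 2 | 5-methyl-3-oxo-2-{(5S,6S,9S)-9-[(tert-butyldimethylsilyl)oxy]-2,6,10-trimethyl-6-[(triethylsilyl)oxy]undeca-1,10-dien-5-yl}-3,6-dihydro-2H-pyran-6-yl acetate (mixture at the two pyranone centres) | C=C(C)[C@H](CC[C@](C)(O[Si](CC)(CC)CC)[C@@H](CCC(C)=C)C1OC(OC(C)=O)C(C)=CC1=O)O[Si](C)(C)C(C)(C)C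
A4 | alternative 2 | oxygen-bridged tricyclic enone (C5–O–C8a bridge, C8 ketone, C6=C7 alkene) with the bis-silylated side chain | C=C(C)[C@H](CC[C@](C)(O[Si](CC)(CC)CC)[C@H]1CC[C@]2(C)C[C@@H]3O[C@]12C(=O)C=C3C)O[Si](C)(C)C(C)(C)C
A5 | alternative 3 | methyl (5R)-5-(2,2-dimethoxyethyl)-5-methylcyclopent-1-ene-1-carboxylate | COC(=O)C1=CCC[C@]1(C)CC(OC)OC
A6 | alternative 3 | (5S)-5-[(tert-butyldimethylsilyl)oxy]-6-methylhept-6-en-2-one | C=C(C)[C@H](CCC(C)=O)O[Si](C)(C)C(C)(C)C
A7 | alternative 3 | cis-fused cyclopentane γ-lactone carrying C1, C1', C8a and C3a, with the dimethyl acetal arm and the silylated side chain | C=C(C)[C@H](CC[C@]1(C)OC(=O)[C@H]2[C@@H]1CC[C@]2(C)CC(OC)OC)O[Si](C)(C)C(C)(C)C
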